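## Structural features

The target (C25H30O6) is an isocoumarin. Benzene ring A (C4a, C5, C6, C7, C8, C8a) is fused through the C4a–C8a bond to an enol-lactone ring (C1, O2, C3, C4) that carries an n-pentyl chain at C3. Ring A has a free hydroxyl at C6 and, at C8 (peri to the lactone carbonyl), an ether oxygen leading to ring B, a 2,4-dihydroxy-6-pentylphenyl group. There is no stereocentre and no configurational double bond, so the task is one of constitution and regiochemistry only. The real difficulty is the diaryl ether: its oxygen is flanked by a hydroxyl and a pentyl group on ring B and by the lactone carbonyl on ring A, and ring B is very electron-rich. The fragile parts are ring B once unmasked (a 4-aryloxyphenol of the hydroxyquinol type, easily oxidised) and the enol lactone, which opens with hydroxide or alkoxide. The key step uses the fact that C1, O2, C3, C4, C4a and C8a with the pentyl chain are a 6-pentyl-2-pyranone whose C3=C4 bond is the future C8a=C4a bond. C8, C7, C6 and C5 with their two oxygens are a 1-aryloxy-3-siloxybutadiene, so ring A needs only the C4a–C5 bond.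

## Logic of the disconnections

18 to 16: the two O–CH3 bonds on ring B and the O–Si bond at C6 are put back. Free 18 is oxidation-prone and its phenols would interfere with the oxidant and the silylating agent used earlier, so all three oxygens stay masked until the end. The demand is one Lewis acid that cleaves three oxygen–protecting-group bonds without base and without attacking the diaryl ether or the enol lactone.

16 to 14 (through 15): the C4a–C5 bond is cut and the hydrogens at C4a and C5 are restored. This is the only ring A bond not already present in a pyranone carrying a four-carbon dioxygenated diene. The gain is a whole benzene ring without any aryl–oxygen coupling. The forward step needs the C7=C8 geometry with pyranone and siloxyvinyl cis, a thermal closure faster than desilylation, and a mild dehydrogenation. The C7=C8 bond of 14 has no acceptor in conjugation and should not rotate thermally, so the geometry has to be set before 14, not during the heating.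

14 to 13: the O–Si bond is cut. The silyl dienol ether is the kinetic enol derivative of a methyl ketone, and 13 is a bench-stable vinylogous ester. Enolisation must go to the methyl group (the only α-position of the ketone), must not touch the pentyl α-CH2 on the pyranone, and must keep the double-bond geometry.

13 to 12 + 6: the C8–O bond is cut. The oxygen-bearing carbon is β to the ketone, so the bond is a conjugate addition of a phenol to an ynone. The cut divides the molecule into two halves of similar size and makes the hindered ether before ring A is aromatic. The demands are that the di-ortho-substituted 6 adds at all and that the product equilibrates to the (E) isomer.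

12 to 11 to 9 + 10: the sp2–sp bond between pyranone C3 and the alkyne is cut, after adjusting the ketone to the alcohol. A terminal ynone is a poor coupling partner, so the four-carbon unit enters as commercial 10. The demands are oxidative addition at the C3–Br bond and an oxidation that leaves the pyranone alone.

9 to 7: the C3–Br bond is cut. C3 is α to the carbonyl and the terminus of the ring dienyl ether, so it is a nucleophilic position of commercial 7. The demand is selectivity for C3 over C5.

6 to 4 to 2 to 1: the aryl C–O bond is traced to an aryl C–CHO bond (oxygen insertion), then the formyl carbon and the two O–CH3 bonds are removed. The new oxygen must sit ortho to the pentyl chain and para to a methoxy group, which is where electrophilic formylation of 2 goes. The demands are that regiochemistry and aryl (not hydride) migration in the oxygen insertion.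

## Other disconnections considered

Alternative 1: The cut is the O–C1' bond of the diaryl ether, made while the two rings are tied as an ester, followed by the C1–O2 lactone bond.
- Forward key step: the ring A salicylic acid is esterified with one hydroxyl of 1 to give depside A2. Anodic oxidation converts the remaining resorcinol phenol into a phenoxonium ion, and the ring A phenol oxygen attacks the carbon para to that hydroxyl, closing the seven-membered ring of depsidone A1. The structure of A1 corresponds to 8-hydroxy-6-pentyl substitution of the dibenzodioxepinone; a 7-hydroxy-9-pentyl name would place the pentyl next to the ester oxygen and would not map onto ring B. Acid would then remove the ketal and the methoxymethyl group, and the freed ketone enol would take the acyl group from the 2'-oxygen, forming the lactone and releasing the 2'-hydroxyl.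
- In favour: it is biomimetic and convergent, both rings start as aromatic compounds, the tether delivers oxygen to C1', and no metal catalyst is needed. The acid-only endgame is better than the boron tribromide finish of the chosen plan.
- Against: the oxidation must select the ring B phenol over the salicylate phenol. The ring B carbon between its two oxygens is also within reach of the tether and would give an isomeric depsidone. A1 is a 4-aryloxyphenol and should be easier to oxidise than A2, so over-oxidation is built in. A2 needs a statistical mono-acylation of a symmetric diol and a ring A acid with a ketal side chain that takes several steps.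
- Comparison: on structure it is the equal of the chosen plan in convergence and addresses the ether more directly. On mechanism it depends on a potential-controlled oxidation of an unprotected electron-rich arene, whereas the chosen plan makes the ether by polar addition before ring A exists. The step count is estimated to be about equal.

Alternative 2: The cut removes both carbon substituents of ring A at once, the C4a–C4 and C8a–C1 bonds, from an aryne that already carries the diaryl ether.
- Forward key step: fluoride generates 3-aryloxy-5-methoxybenzyne from silylaryl triflate A4. The enolate of dimethyl malonate A5 adds at the aryne carbon remote from the aryloxy group, the aryl anion attacks an ester carbonyl, and fragmentation of the four-membered ring gives homophthalate A3. Hydrolysis, acylation with a hexanoyl unit, decarboxylative lactonisation and triple demethylation would follow.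
- In favour: aryne insertion into a malonate C–C bond is a known reaction type, and the 3-oxygen substituent directs the ester next to the ether as required. All intermediates are robust aromatics with no double-bond geometry and no dehydrogenation. On regiochemical certainty of the key step and robustness of intermediates it is better than the chosen plan.
- Against: the ether must be present in A4, so the hindered, electron-rich 6 has to be O-arylated with a dioxygenated aryl halide, the very coupling the chosen plan avoids. A4 also needs selective mono-arylation, mono-methylation, ortho-silylation and triflation of a symmetrical triol. The pentyl chain and lactone are then added in further steps.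
- Comparison: the mechanism of the key step is more secure, but the difficulty moves to the aryl–oxygen coupling. The step count is estimated at twelve to fourteen, against ten.

Alternative 3: The cut dissolves ring B, breaking C1'–C6' and C3'–C4', so that ring B is built on the oxygen of a ring A phenol.
- Forward key step: methoxide adds the aryloxy-bearing carbon of acetoacetate A7 to methyl (E)-oct-2-enoate A8, and the acetyl methyl then closes onto the enoate ester to give cyclohexanedione A6 as a diastereomer mixture. Its aryloxy residue is 5-methoxy-2-(methoxycarbonyl)-3-methylphenoxy, with the methyl ortho and the methoxy para to the ester; a 3-methoxy-5-methyl residue would misplace the C6 oxygen. Dealkoxycarbonylation and dehydrogenation would give the resorcinol ring, and lateral metalation of the ortho-methyl benzoate with acylation would build the lactone.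
- In favour: the ether bond comes from simple O-alkylation of a phenol with a halo-acetoacetate, which is better than any aryl–oxygen bond construction and at least the equal of the chosen conjugate addition. The reagents are cheap, no transition metal is needed, and the diastereomers of A6 are irrelevant.
- Against: the Michael donor is a fully substituted carbon adding to a β-alkyl enoate, so the addition is slow and reversible. The carbanion of A7 sits five atoms from the ortho ester on the aromatic ring, so a Dieckmann closure to a benzofuranone competes. The adduct is a non-enolisable β-keto ester open to deacetylation by methoxide. Aromatisation, phenol protection and the late lactone construction add length.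
- Comparison: on mechanism it offers more competing ionic pathways in the key step than the pericyclic closure. On step count it is estimated at eleven to thirteen, so the chosen plan is shorter.

Key step: step 9

Remarks on the chemistry:
- Compound 10 is used as the racemate. Its stereocentre is removed in step 6, and the transient C4a centre of 15 is removed by aromatisation.
- For 13 the isomer with the aryloxy group anti to the acetyl group is taken to be the thermodynamic one, as is usual for vinylogous esters.

## Steps

Step 1
Reactants: 1 olivetol (5-pentylbenzene-1,3-diol)
Product: 2 1,3-dimethoxy-5-pentylbenzene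
Conditions: MeI (2.5 equiv), K2CO3 (3 equiv), acetone, reflux
Reagents that add atoms: iodomethane, CI
Why: Williamson ether synthesis; both phenoxides are methylated in one operation, and a carbonate base in acetone favours O- over C-alkylation.

Step 2
Reactants: 2 1,3-dimethoxy-5-pentylbenzene
Product: 4 2,4-dimethoxy-6-pentylbenzaldehyde, via iminium chloride 3 (not isolated)
Conditions: POCl3 (1.2 equiv), DMF, 0 °C to 60 °C; then aq. NaOAc, rt
Reagents that add atoms: N,N-dimethylformamide, CN(C)C=O (formyl carbon); water, O (aldehyde oxygen)
Why: Vilsmeier–Haack formylation; the chloroiminium ion should attack the position para to one methoxy and ortho to the other, next to the pentyl chain, in preference to the more crowded site between the two methoxy groups, and hydrolysis of 3 gives the aldehyde.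

Step 3
Reactants: 4 2,4-dimethoxy-6-pentylbenzaldehyde
Product: 6 2,4-dimethoxy-6-pentylphenol, via aryl formate 5 (not isolated)
Conditions: mCPBA (1.2 equiv), CH2Cl2, 0 °C to rt; then K2CO3 (cat.), MeOH, rt
Reagents that add atoms: 3-chloroperoxybenzoic acid, OOC(=O)c1cccc(Cl)c1
Why: Baeyer–Villiger oxidation of an electron-rich benzaldehyde (Dakin-type); the ortho,para-dimethoxyaryl group migrates in the peracid adduct to give formate 5, and methanolysis releases the phenol.

Step 4
Reactants: 7 6-pentyl-2H-pyran-2-one
Product: 9 3-bromo-6-pentyl-2H-pyran-2-one, via dibromide 8 (not isolated)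
Conditions: Br2 (1.05 equiv), CH2Cl2, 0 °C, dark; then Et3N (1.5 equiv), 0 °C to rt
Reagents that add atoms: bromine, BrBr
Why: Ionic bromination of a 2-pyranone by addition–elimination; bromine should add at C3 (α to the carbonyl, terminus of the ring dienyl ether) with bromide capture at C4 to give 8, and Et3N then removes the acidic C3 hydrogen and expels the allylic C4 bromide.

Step 5
Reactants: 9 3-bromo-6-pentyl-2H-pyran-2-one; 10 but-3-yn-2-ol
Product: 11 3-(3-hydroxybut-1-yn-1-yl)-6-pentyl-2H-pyran-2-one
Conditions: PdCl2(PPh3)2 (3 mol%), CuI (5 mol%), Et3N, THF, rt to 40 °C
Reagents that add atoms: none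
Why: Sonogashira coupling; the C3–Br bond of an α-bromo unsaturated lactone undergoes oxidative addition readily, and the free secondary alcohol is tolerated.

Step 6
Reactants: 11 3-(3-hydroxybut-1-yn-1-yl)-6-pentyl-2H-pyran-2-one
Product: 12 3-(3-oxobut-1-yn-1-yl)-6-pentyl-2H-pyran-2-one
Conditions: MnO2 (activated, 10 equiv), CH2Cl2, rt
Reagents that add atoms: none
Why: MnO2 oxidation of a propargylic alcohol to the ynone under neutral heterogeneous conditions that should leave the pyranone untouched; the carbinol stereocentre disappears.

Step 7
Reactants: 12 3-(3-oxobut-1-yn-1-yl)-6-pentyl-2H-pyran-2-one; 6 2,4-dimethoxy-6-pentylphenol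
Product: 13 3-[(1E)-1-(2,4-dimethoxy-6-pentylphenoxy)-3-oxobut-1-en-1-yl]-6-pentyl-2H-pyran-2-one
Conditions: DABCO (20 mol%), MeCN, rt to 50 °C
Reagents that add atoms: none
Why: Oxa-Michael addition of a phenol to an ynone under nucleophilic amine catalysis; the oxygen adds to the alkyne carbon β to the ketone (the one on pyranone C3), and reversible addition–elimination of DABCO or phenoxide at that carbon should equilibrate the vinylogous ester to the (E) isomer, which places pyranone and acetyl cis.

Step 8
Reactants: 13 3-[(1E)-1-(2,4-dimethoxy-6-pentylphenoxy)-3-oxobut-1-en-1-yl]-6-pentyl-2H-pyran-2-one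
Product: 14 3-[(1E)-3-[(tert-butyldimethylsilyl)oxy]-1-(2,4-dimethoxy-6-pentylphenoxy)buta-1,3-dien-1-yl]-6-pentyl-2H-pyran-2-one
Conditions: TBSOTf (1.2 equiv), Et3N (2 equiv), Et2O, 0 °C
Reagents that add atoms: tert-butyldimethylsilyl trifluoromethanesulfonate, CC(C)(C)[Si](C)(C)OS(=O)(=O)C(F)(F)F
Why: Silyl enol ether formation by soft enolisation; the silyl triflate activates the basic vinylogous-ester carbonyl, Et3N removes a proton from the methyl group (the only α-position), the C=C geometry is retained at 0 °C, and the limited amount of silyl triflate spares the less basic pyranone carbonyl.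

Step 9
Reactants: 14 3-[(1E)-3-[(tert-butyldimethylsilyl)oxy]-1-(2,4-dimethoxy-6-pentylphenoxy)buta-1,3-dien-1-yl]-6-pentyl-2H-pyran-2-one
Product: 16 6-[(tert-butyldimethylsilyl)oxy]-8-(2,4-dimethoxy-6-pentylphenoxy)-3-pentyl-1H-isochromen-1-one, via dihydroisocoumarin 15 (not isolated)
Conditions: o-xylene (0.01 M, degassed), 140 °C, sealed tube; then DDQ (1.1 equiv), 0 °C to rt
Reagents that add atoms: none
Why: On heating, the triene C5=C6–C7=C8–C8a=C4a of 14 should adopt the s-cis,s-cis conformation and close by a thermally allowed disrotatory 6π electrocyclisation, forming the C4a–C5 bond and the six-membered carbocycle of 15; DDQ then abstracts hydride from C5 (the cation is stabilised by the C6 siloxy and C8 aryloxy groups) and loss of the C4a proton gives aromatic ring A. The closest known reaction type is the benzannulation of dienyl-substituted unsaturated lactones and 2-siloxyhexatrienes by thermal electrocyclisation and dehydrogenation. The pyranone C3=C4 bond serves as the terminal two-electron component, and the loss of its weak cyclic conjugation is offset by the push–pull dienoate (C6 siloxy to C1 carbonyl) formed in 15. The C4a centre of 15 is created racemic and erased on aromatisation, so no control element is needed. The selectivity required is the C7=C8 geometry with pyranone and siloxyvinyl cis; it is set under equilibrating conditions in step 7 and kept in step 8, because this double bond has no acceptor in conjugation in 14 and should not isomerise on heating. No other triene is available, since ring B is attached through oxygen and the lactone carbonyl is cross-conjugated. High dilution suppresses intermolecular Diels–Alder reaction between the siloxydiene and a pyranone, and a slight excess of DDQ at 0 °C should spare ring B and the pentyl benzylic positions, which lie meta to the methoxy groups.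

Step 10
Reactants: 16 6-[(tert-butyldimethylsilyl)oxy]-8-(2,4-dimethoxy-6-pentylphenoxy)-3-pentyl-1H-isochromen-1-one
Product: 18 8-(2,4-dihydroxy-6-pentylphenoxy)-6-hydroxy-3-pentyl-1H-isochromen-1-one, via tris(dibromoboryl) ether 17 (not isolated)
Conditions: BBr3 (6 equiv), CH2Cl2, −78 °C to rt, Ar; then H2O, 0 °C, aq. Na2S2O4 wash
Reagents that add atoms: none
Why: Lewis-acid ether cleavage; BBr3 coordinates each methoxy oxygen and bromide removes the methyl group by SN2, while Si–O/B–Br exchange converts the aryl silyl ether into the aryl dibromoborate, giving 17, and water hydrolyses the three B–O bonds. The diaryl ether and the enol lactone offer no sp3 carbon on oxygen and should survive; inert atmosphere and the dithionite wash protect the freed ring B.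

## Compound list

1 | olivetol (5-pentylbenzene-1,3-diol) | CCCCCc1cc(O)cc(O)c1 | starting material
2 | 1,3-dimethoxy-5-pentylbenzene | CCCCCc1cc(OC)cc(OC)c1 | intermediate
3 | N-[(2,4-dimethoxy-6-pentylphenyl)methylidene]-N-methylmethanaminium chloride (not isolated) | CCCCCc1cc(OC)cc(OC)c1C=[N+](C)C.[Cl-] | intermediate
4 | 2,4-dimethoxy-6-pentylbenzaldehyde | CCCCCc1cc(OC)cc(OC)c1C=O | intermediate
5 | 2,4-dimethoxy-6-pentylphenyl formate (not isolated) | CCCCCc1cc(OC)cc(OC)c1OC=O | intermediate
6 | 2,4-dimethoxy-6-pentylphenol | CCCCCc1cc(OC)cc(OC)c1O | intermediate
7 | 6-pentyl-2H-pyran-2-one | CCCCCc1cccc(=O)o1 | starting material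
8 | 3,4-dibromo-6-pentyl-3,4-dihydro-2H-pyran-2-one (stereoisomer mixture, not isolated) | CCCCCC1=CC(Br)C(Br)C(=O)O1 | intermediate
9 | 3-bromo-6-pentyl-2H-pyran-2-one | CCCCCc1ccc(Br)c(=O)o1 | intermediate
10 | but-3-yn-2-ol (racemic) | CC(O)C#C | starting material
11 | 3-(3-hydroxybut-1-yn-1-yl)-6-pentyl-2H-pyran-2-one (racemic) | CCCCCc1ccc(C#CC(C)O)c(=O)o1 | intermediate
12 | 3-(3-oxobut-1-yn-1-yl)-6-pentyl-2H-pyran-2-one | CCCCCc1ccc(C#CC(C)=O)c(=O)o1 | intermediate
13 | 3-[(1E)-1-(2,4-dimethoxy-6-pentylphenoxy)-3-oxobut-1-en-1-yl]-6-pentyl-2H-pyran-2-one | CCCCCc1ccc(/C(Oc2c(OC)cc(OC)cc2CCCCC)=C\C(C)=O)c(=O)o1 | intermediate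
14 | 3-[(1E)-3-[(tert-butyldimethylsilyl)oxy]-1-(2,4-dimethoxy-6-pentylphenoxy)buta-1,3-dien-1-yl]-6-pentyl-2H-pyran-2-one | CCCCCc1ccc(/C(Oc2c(OC)cc(OC)cc2CCCCC)=C\C(=C)O[Si](C)(C)C(C)(C)C)c(=O)o1 | intermediate
15 | 6-[(tert-butyldimethylsilyl)oxy]-8-(2,4-dimethoxy-6-pentylphenoxy)-3-pentyl-4a,5-dihydro-1H-isochromen-1-one (racemic, not isolated) | CCCCCC1=CC2CC(O[Si](C)(C)C(C)(C)C)=CC(Oc3c(OC)cc(OC)cc3CCCCC)=C2C(=O)O1 | intermediate
16 | 6-[(tert-butyldimethylsilyl)oxy]-8-(2,4-dimethoxy-6-pentylphenoxy)-3-pentyl-1H-isochromen-1-one | CCCCCc1cc2cc(O[Si](C)(C)C(C)(C)C)cc(Oc3c(OC)cc(OC)cc3CCCCC)c2c(=O)o1 | intermediate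
17 | 6-[(dibromoboranyl)oxy]-8-{2,4-bis[(dibromoboranyl)oxy]-6-pentylphenoxy}-3-pentyl-1H-isochromen-1-one (not isolated) | CCCCCc1cc2cc(OB(Br)Br)cc(Oc3c(OB(Br)Br)cc(OB(Br)Br)cc3CCCCC)c2c(=O)o1 | intermediate
18 | 8-(2,4-dihydroxy-6-pentylphenoxy)-6-hydroxy-3-pentyl-1H-isochromen-1-one | CCCCCc1cc2cc(O)cc(Oc3c(O)cc(O)cc3CCCCC)c2c(=O)o1 | target

## Step count and least certain steps

Total step count: 10. Longest linear sequence: 7 steps (steps 4 to 10; the branch through steps 1 to 3 and 7 to 10 is equally long).

Step 9 (key step). The most likely failure is a ring closure that is too slow, because the pyranone C3=C4 bond must give up its cyclic conjugation; desilylation and oligomerisation of the siloxydiene would then compete at 140 °C. Partial over-oxidation of ring B by DDQ is a second concern. The fallback makes the same C4a–C5 bond by an ionic route and sets out from 13. LiN(SiMe3)2 in THF at −78 °C to 0 °C should deprotonate the methyl ketone, and the cross-conjugated enolate should add to pyranone C4 in an intramolecular Michael reaction. Protonation with aq. NH4Cl would give 8-(2,4-dimethoxy-6-pentylphenoxy)-3-pentyl-4a,5-dihydro-1H-isochromene-1,6(8aH)-dione F1. DDQ in CH2Cl2 would dehydrogenate it to 6-hydroxy-8-(2,4-dimethoxy-6-pentylphenoxy)-3-pentyl-1H-isochromen-1-one F2. Under the conditions of step 10, F2 comes back to the route at 17 and so reaches 18.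

Step 4. The most likely failure is competing electrophilic attack at C5, the β-carbon of the ring enol ether, giving regioisomeric or doubly brominated material that is hard to separate. The fallback fixes bromine at C3 on a lactone that has only one alkene. It does not set out from an earlier numbered compound: commercial 6-pentyl-5,6-dihydro-2H-pyran-2-one F3 (either enantiomer or the racemate, since the stereocentre is lost) takes the place of 7. Br2 in CH2Cl2 would give 3,4-dibromo-6-pentyloxan-2-one F4, and Et3N in the same flask would eliminate HBr to 3-bromo-6-pentyl-5,6-dihydro-2H-pyran-2-one F5. Allylic bromination with NBS and AIBN in refluxing PhCF3 would give 3,5-dibromo-6-pentyl-5,6-dihydro-2H-pyran-2-one F6. Et3N would then eliminate HBr across C5–C6, and the sequence comes back to the route at 9.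

Step 7. The most likely failure is slow addition of the di-ortho-substituted phenol, which would let amine-initiated oligomerisation of the ynone take over, or a kinetic anti-addition geometry that does not equilibrate. The fallback replaces catalytic addition by stoichiometric addition–elimination and sets out from 12. LiCl in AcOH should add HCl across the alkyne to give 3-[(1Z)-1-chloro-3-oxobut-1-en-1-yl]-6-pentyl-2H-pyran-2-one F7. Treatment of F7 with 6 and K2CO3 in DMF at rt to 50 °C should displace chloride, and the stoichiometric phenoxide should equilibrate the vinylogous ester, so the sequence comes back at 13.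

Step 10. The most likely failure is incomplete cleavage of the aryl silyl ether by the Lewis acid, because its oxygen is para to the lactone carbonyl and weakly basic; air oxidation of the freed ring B during work-up is the second concern. The fallback uses two orthogonal reagents and sets out from 16. BBr3 at −78 °C to 0 °C would remove only the methyl groups and give 6-[(tert-butyldimethylsilyl)oxy]-8-(2,4-dihydroxy-6-pentylphenoxy)-3-pentyl-1H-isochromen-1-one F8. KHF2 in MeOH at rt would then cleave the phenolic silyl ether without base strong enough to open the lactone, and the sequence comes back at 18.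

## Further compounds

F1 | step 9 | 8-(2,4-dimethoxy-6-pentylphenoxy)-3-pentyl-4a,5-dihydro-1H-isochromene-1,6(8aH)-dione (stereoisomer mixture) | CCCCCC1=CC2CC(=O)C=C(Oc3c(OC)cc(OC)cc3CCCCC)C2C(=O)O1
F2 | step 9 | 6-hydroxy-8-(2,4-dimethoxy-6-pentylphenoxy)-3-pentyl-1H-isochromen-1-one | CCCCCc1cc2cc(O)cc(Oc3c(OC)cc(OC)cc3CCCCC)c2c(=O)o1
F3 | step 4 | 6-pentyl-5,6-dihydro-2H-pyran-2-one | CCCCCC1CC=CC(=O)O1
F4 | step 4 | 3,4-dibromo-6-pentyloxan-2-one (stereoisomer mixture) | CCCCCC1CC(Br)C(Br)C(=O)O1
F5 | step 4 | 3-bromo-6-pentyl-5,6-dihydro-2H-pyran-2-one | CCCCCC1CC=C(Br)C(=O)O1
F6 | step 4 | 3,5-dibromo-6-pentyl-5,6-dihydro-2H-pyran-2-one (stereoisomer mixture) | CCCCCC1OC(=O)C(Br)=CC1Br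
F7 | step 7 | 3-[(1Z)-1-chloro-3-oxobut-1-en-1-yl]-6-pentyl-2H-pyran-2-one | CCCCCc1ccc(/C(Cl)=C/C(C)=O)c(=O)o1
F8 | step 10 | 6-[(tert-butyldimethylsilyl)oxy]-8-(2,4-dihydroxy-6-pentylphenoxy)-3-pentyl-1H-isochromen-1-one | CCCCCc1cc2cc(O[Si](C)(C)C(C)(C)C)cc(Oc3c(O)cc(O)cc3CCCCC)c2c(=O)o1
A1 | alternative 1 | 8-hydroxy-3-(methoxymethoxy)-6-pentyl-1-[(2-pentyl-1,3-dioxolan-2-yl)methyl]-11H-dibenzo[b,e][1,4]dioxepin-11-one | O=C1Oc2cc(O)cc(CCCCC)c2Oc2cc(OCOC)cc(CC3(CCCCC)OCCO3)c21
A2 | alternative 1 | 3-hydroxy-5-pentylphenyl 2-hydroxy-4-(methoxymethoxy)-6-[(2-pentyl-1,3-dioxolan-2-yl)methyl]benzoate | CCCCCc1cc(O)cc(OC(=O)c2c(O)cc(OCOC)cc2CC3(CCCCC)OCCO3)c1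
A3 | alternative 2 | methyl 2-(2,4-dimethoxy-6-pentylphenoxy)-4-methoxy-6-(2-methoxy-2-oxoethyl)benzoate | COC(=O)Cc1cc(OC)cc(Oc2c(OC)cc(OC)cc2CCCCC)c1C(=O)OC
A4 | alternative 2 | 3-(2,4-dimethoxy-6-pentylphenoxy)-5-methoxy-2-(trimethylsilyl)phenyl trifluoromethanesulfonate | COc1cc(OS(=O)(=O)C(F)(F)F)c([Si](C)(C)C)c(Oc2c(OC)cc(OC)cc2CCCCC)c1
A5 | alternative 2 | dimethyl malonate | COC(=O)CC(=O)OC
A6 | alternative 3 | methyl 1-[5-methoxy-2-(methoxycarbonyl)-3-methylphenoxy]-2,4-dioxo-6-pentylcyclohexane-1-carboxylate (diastereomer mixture) | COC(=O)C1(Oc2cc(OC)cc(C)c2C(=O)OC)C(CCCCC)CC(=O)CC1=O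
A7 | alternative 3 | methyl 4-methoxy-2-[(1-methoxy-1,3-dioxobutan-2-yl)oxy]-6-methylbenzoate | COC(=O)C(Oc1cc(OC)cc(C)c1C(=O)OC)C(C)=O
A8 | alternative 3 | methyl (E)-oct-2-enoate | CCCCC/C=C/C(=O)OC
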